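**Retrosynthetic overview**
1. Target ⇒ late C5 angeloylation (Yamaguchi), C2 enone from a C2 aldehyde (Nozaki–Hiyama–Kishi propenylation, then oxidation), exo-methylene by Mannich methylenation of the cis-lactone.
2. cis-γ-Lactone (C6–O, C7–C11) ⇒ Ueno–Stork radical cyclisation of a C6 bromoacetal onto the C7=C8 alkene of a cycloheptene, itself from ring-closing metathesis of a 1,8-diene.
3. Diene ⇒ Brown (Z)-γ-alkoxyallylboration of a C5 aldehyde (sets C5, C6) and 1,3-anti directed reduction of a C9 vinyl ketone (sets C9).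
4. C9–C10–C1 core ⇒ key intermolecular Mukaiyama aldol (Evans copper–bis(oxazoline)) of an α-keto ester (C5–C1–C2) with a thiopropionate silyl ketene acetal (C9, C10, C14); it forms the C1–C10 bond and both stereocentres.
5. Ring order: seven-membered carbocycle first (metathesis), lactone ring second (radical cyclisation, oxidation).

Assumption: atom labels follow the target as a 4,5-seco-guaianolide (C1 = C(OH) bearing C2(=O)–C3=C4–C15; C5 = CH–O-angeloyl; C6 = lactone O–CH; C7 = ring-fusion CH; C8 = CH2; C9 = CH–OH; C10 = CH–CH3 (C14); C11/C12/C13 = lactone α-C, C=O, =CH2); descriptors in names are CIP letters at these labels (target 1S,5S,6R,7S,9R,10S); angelic acid, (E)-1-iodoprop-1-ene, the box ligand and (−)-Ipc2BOMe are bought.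

**Route**

Step 1
Reactants: 1 methyl acrylate
Product: 2 methyl 2,3-dihydroxypropanoate (racemic)
Conditions: K2OsO4·2H2O (1 mol%), NMO, acetone/H2O 4:1, rt
Reagents that add atoms: N-methylmorpholine N-oxide C[N+]1([O-])CCOCC1; water O
Why: Upjohn syn-dihydroxylation of the acrylate; the racemic carbinol centre is erased in step 3.

Step 2
Reactants: 2 methyl 2,3-dihydroxypropanoate
Product: 3 methyl 3-(tert-butyldimethylsilyloxy)-2-hydroxypropanoate (racemic)
Conditions: TBSCl (1.05 equiv), imidazole, CH2Cl2, 0 °C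
Reagents that add atoms: tert-butyldimethylsilyl chloride CC(C)(C)[Si](C)(C)Cl
Why: Silyl ether formation is selective for the primary over the secondary α-hydroxy-ester alcohol on steric grounds.

Step 3
Reactants: 3 methyl 3-(tert-butyldimethylsilyloxy)-2-hydroxypropanoate
Product: 4 methyl 3-(tert-butyldimethylsilyloxy)-2-oxopropanoate
Conditions: Dess–Martin periodinane, NaHCO3, CH2Cl2, rt
Reagents that add atoms: none
Why: Dess–Martin oxidation gives the α-keto ester under anhydrous, non-basic conditions that avoid hydrate formation and silyl loss.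

Step 4
Reactants: 5 S-ethyl propanethioate
Product: 6 (Z)-1-(ethylthio)-1-(trimethylsilyloxy)prop-1-ene
Conditions: LiN(i-Pr)2, THF, −78 °C; TMSCl, −78 °C → rt
Reagents that add atoms: chlorotrimethylsilane C[Si](C)(C)Cl
Why: Kinetic enolisation in THF followed by O-silylation (enol silane formation) gives the (Z)-silyl ketene thioacetal used in Mukaiyama aldol chemistry.

Step 5
Reactants: 4 methyl 3-(tert-butyldimethylsilyloxy)-2-oxopropanoate; 6 (Z)-1-(ethylthio)-1-(trimethylsilyloxy)prop-1-ene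
Product: 7 (1S,10R)-EtS-C9(=O)-C10H(Me)-C1(OTMS)(CO2Me)-C5H2-OTBS
Conditions: Cu(OTf)2 (10 mol%), (R,R)-t-Bu-box (11 mol%), THF, −78 °C; silica filtration (TMS ether kept)
Reagents that add atoms: none
Why: Evans copper–bis(oxazoline) Mukaiyama aldol: the keto ester binds copper through both carbonyls, the ligand shields one ketone face, and the open transition state gives the syn adduct (C10-Me/C1-O across the succinate chain), so the C1–C10 bond, C1 (S) and C10 are set together with silyl transfer to O1.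

Step 6
Reactants: 7 aldol adduct thioester
Product: 8 (1S,10R)-O=C9H-C10H(Me)-C1(OTMS)(CO2Me)-C5H2-OTBS
Conditions: Et3SiH, 10% Pd/C, acetone, rt
Reagents that add atoms: none
Why: Fukuyama reduction converts the thioester to the aldehyde chemoselectively, leaving the methyl ester and both silyl ethers.

Step 7
Reactants: 8 aldehyde
Product: 9 (1S,10S)-H2C=C8H-C9H(OH)-C10H(Me)-C1(OTMS)(CO2Me)-C5H2-OTBS (C9 epimers)
Conditions: CH2=CHMgBr (1.2 equiv), THF, −78 °C; aq. NH4Cl
Reagents that add atoms: vinylmagnesium bromide C=C[Mg]Br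
Why: Grignard 1,2-addition is faster to the aldehyde than to the hindered ester at −78 °C; the C9 mixture is irrelevant because C9 is oxidised next.

Step 8
Reactants: 9 allylic alcohols
Product: 11 (1S,10R)-H2C=C8H-C9(=O)-C10H(Me)-C1(OH)(CO2Me)-C5H2-OTBS, via TMS-protected vinyl ketone 10 (not isolated)
Conditions: Dess–Martin periodinane, NaHCO3, CH2Cl2, 0 °C; then AcOH/THF/H2O 3:1:1, rt
Reagents that add atoms: none
Why: Dess–Martin oxidation gives the enone and mild acidic hydrolysis removes only the labile tertiary TMS ether, freeing the hydroxyl that directs the next reduction.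

Step 9
Reactants: 11 β-hydroxy vinyl ketone
Product: 12 (1S,9R,10S)-H2C=C8H-C9H(OH)-C10H(Me)-C1(OH)(CO2Me)-C5H2-OTBS
Conditions: Me4NBH(OAc)3, MeCN/AcOH 1:1, −30 °C
Reagents that add atoms: none
Why: Evans–Saksena hydroxyl-directed reduction delivers hydride intramolecularly through a chair in which C10-Me, CH2OTBS and the vinyl group are all equatorial, giving the 1,3-anti diol and thus C9 (R).

Step 10
Reactants: 12 anti-diol
Product: 13 (1S,9R,10S)-H2C=C8H-C9H(OTIPS)-C10H(Me)-C1(OH)(CO2Me)-C5H2-OTBS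
Conditions: TIPSOTf (1.1 equiv), 2,6-lutidine, CH2Cl2, −78 → −20 °C
Reagents that add atoms: triisopropylsilyl triflate CC(C)[Si](C(C)C)(C(C)C)OS(=O)(=O)C(F)(F)F
Why: Silylation takes the secondary allylic hydroxyl and leaves the far more hindered tertiary C1 hydroxyl.

Step 11
Reactants: 13 TIPS ether
Product: 14 (1R,9R,10S)-H2C=C8H-C9H(OTIPS)-C10H(Me)-C1(OH)(C2H2OH)-C5H2-OTBS
Conditions: LiBH4, THF/MeOH, 0 °C → rt
Reagents that add atoms: none
Why: Borohydride reduction of the α-hydroxy ester (assisted by the neighbouring hydroxyl) gives the C2 primary alcohol without touching silyl ethers or the alkene.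

Step 12
Reactants: 14 diol
Product: 15 (1R,9R,10S)-C1/C2-O-isopropylidene acetal of 14
Conditions: 2,2-dimethoxypropane, PPTS, CH2Cl2, rt
Reagents that add atoms: 2,2-dimethoxypropane COC(C)(C)OC
Why: Transketalisation closes the favoured five-membered dioxolane on the 1,2-diol, masking C1–OH and C2–OH together.

Step 13
Reactants: 15 acetonide
Product: 16 (1S,9R,10S)-C5H2-OH alcohol (C1/C2 acetonide; C9-OTIPS)
Conditions: HF·pyridine, pyridine, THF, 0 °C → rt
Reagents that add atoms: none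
Why: Buffered fluoride desilylation removes the primary TBS ether much faster than the secondary TIPS ether.

Step 14
Reactants: 16 primary alcohol
Product: 17 (1R,9R,10S)-C5H=O aldehyde (C1/C2 acetonide; C9-OTIPS)
Conditions: Dess–Martin periodinane, NaHCO3, CH2Cl2, rt
Reagents that add atoms: none
Why: Dess–Martin oxidation gives an aldehyde whose α-carbon is quaternary, so it cannot epimerise or enolise.

Step 15
Reactants: 18 allyl alcohol
Product: 19 allyl methoxymethyl ether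
Conditions: MOMCl, i-Pr2NEt, CH2Cl2, 0 °C → rt
Reagents that add atoms: chloromethyl methyl ether COCCl
Why: O-Alkylation (acetal ether formation) provides the precursor of the γ-alkoxyallyl reagent.

Step 16
Reactants: 17 aldehyde; 19 allyl methoxymethyl ether
Product: 21 (1R,5S,6R,9R,10S)-H2C=C8H-C9H(OTIPS)-C10H(Me)-C1(acetonide)-C5H(OH)-C6H(OMOM)-C7H=CH2, via alkoxyallylborane 20 (not isolated)
Conditions: 19, sec-BuLi, THF, −78 °C; (−)-Ipc2BOMe; BF3·OEt2; then 17, −78 °C → rt; NaOH, H2O2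
Reagents that add atoms: none
Why: Brown asymmetric (Z)-γ-alkoxyallylboration (carbonyl allylation): the chair transition state converts the Z-geometry into the syn C5-OH/C6-OMOM pair, and the (+)-α-pinene-derived isopinocampheyl groups select the aldehyde face giving C5 (S) and C6 (R).

Step 17
Reactants: 21 homoallylic alcohol
Product: 22 (1R,5S,6R,9R,10S)-C5-O-triethylsilyl ether of 21
Conditions: TESOTf, 2,6-lutidine, CH2Cl2, −78 → 0 °C
Reagents that add atoms: triethylsilyl triflate CC[Si](CC)(CC)OS(=O)(=O)C(F)(F)F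
Why: The reactive silyl triflate protects the hindered C5 hydroxyl so that only C6–O is unveiled later.

Step 18
Reactants: 22 diene
Product: 23 (1R,5S,6R,9R,10S)-cycloheptene (C7=C8; C1/C2 acetonide; C5-OTES; C6-OMOM; C9-OTIPS; C10-Me)
Conditions: second-generation Grubbs catalyst (H2IMes)(PCy3)Cl2Ru=CHPh (10 mol%), CH2Cl2 (2 mM), 40 °C
Reagents that add atoms: none
Why: Ring-closing metathesis of the two terminal vinyl groups forms the seven-membered ring with loss of ethylene and creates no stereocentre.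

Step 19
Reactants: 23 cycloheptene
Product: 24 (1R,5S,6R,9R,10S)-C6-OH allylic alcohol
Conditions: TMSOTf, 2,2'-bipyridyl, CH2Cl2, 0 °C; then H2O
Reagents that add atoms: none
Why: Fujioka MOM cleavage proceeds through a bipyridinium intermediate under non-acidic conditions, which should spare the ketal and the silyl ethers.

Step 20
Reactants: 24 allylic alcohol
Product: 25 C6-O-CH(OEt)CH2Br mixed bromoacetal of 24 (acetal epimers)
Conditions: NBS, ethyl vinyl ether, CH2Cl2, −40 → 0 °C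
Reagents that add atoms: N-bromosuccinimide O=C1CCC(=O)N1Br; ethyl vinyl ether C=COCC
Why: Bromoalkoxylation of the vinyl ether by the only free hydroxyl installs the Ueno–Stork radical precursor.

Step 21
Reactants: 25 bromoacetal
Product: 26 (1R,5S,6R,7S,9R,10S)-cis-fused 2-ethoxytetrahydrofuran (O–C6; C7–C11H2–C12H(OEt); C8H2)
Conditions: Bu3SnH, AIBN (cat.), PhH (0.01 M), 80 °C, slow addition
Reagents that add atoms: none
Why: Ueno–Stork 5-exo-trig radical cyclisation: the two-atom tether on O6 can only reach C7 from the face of the C6–O bond, giving the cis ring fusion and C7 (S), with C8 reduced to CH2.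

Step 22
Reactants: 26 cyclic acetal
Product: 27 (1R,5S,6R,7S,9R,10S)-cis-fused γ-lactone (C12=O)
Conditions: mCPBA, BF3·OEt2 (cat.), CH2Cl2, 0 °C
Reagents that add atoms: 3-chloroperbenzoic acid OOC(=O)c1cccc(Cl)c1
Why: Grieco oxidation (Lewis-acid-promoted peracid oxidation of a 2-alkoxytetrahydrofuran) gives the lactone without aqueous acid.

Step 23
Reactants: 27 lactone
Product: 28 C11-(dimethylaminomethyl) lactone (C11 epimers)
Conditions: LiN(i-Pr)2, THF, −78 °C; then (CH2=NMe2)I, −78 °C → rt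
Reagents that add atoms: Eschenmoser's salt C=[N+](C)C.[I-]
Why: Mannich reaction of the lactone lithium enolate (the only enolisable position) with the preformed iminium salt adds C13.

Step 24
Reactants: 28 Mannich base
Product: 30 (1R,5S,6R,7S,9R,10S)-α-methylene lactone (C11=C13H2), via trimethylammonium iodide 29 (not isolated)
Conditions: MeI, MeOH, rt; then NaHCO3, CH2Cl2/H2O, rt
Reagents that add atoms: none
Why: N-Quaternisation followed by base-induced β-elimination of trimethylamine gives the exocyclic methylene.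

Step 25
Reactants: 30 α-methylene lactone
Product: 31 (1R,5S,6R,7S,9R,10S)-C5-OH alcohol
Conditions: HF·pyridine, pyridine, THF, 0 °C
Reagents that add atoms: none
Why: Fluoride desilylation removes the TES ether far faster than the TIPS ether and does not affect the ketal or the Michael acceptor.

Step 26
Reactants: 31 alcohol
Product: 32 (1R,5S,6R,7S,9R,10S)-C5-O-angelate
Conditions: angelic acid, 2,4,6-trichlorobenzoyl chloride, Et3N, PhMe, rt; then 31, PhMe, 75 °C
Reagents that add atoms: angelic acid C/C=C(/C)C(=O)O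
Why: Yamaguchi esterification through the mixed anhydride, run without DMAP to suppress angelate-to-tiglate isomerisation, acylates the only free hydroxyl.

Step 27
Reactants: 32 angelate
Product: 33 (1R,5S,6R,7S,9R,10S)-C1-OH/C2H2-OH diol
Conditions: AcOH/H2O 4:1, 40 °C
Reagents that add atoms: none
Why: Acid-catalysed ketal hydrolysis frees the diol while the TIPS ether, angelate and methylene lactone tolerate mild acid.

Step 28
Reactants: 33 diol
Product: 34 (1S,5S,6R,7S,9R,10S)-C2H=O α-hydroxy aldehyde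
Conditions: IBX, DMSO, rt
Reagents that add atoms: none
Why: IBX oxidises the primary alcohol and, unlike periodinane or periodate reagents, does not cleave the 1,2-diol; the tertiary hydroxyl is inert.

Step 29
Reactants: 34 aldehyde
Product: 35 (1R,5S,6R,7S,9R,10S)-C2H(OH)-C3H=C4H-CH3 (E) allylic alcohol (C2 epimers)
Conditions: (E)-1-iodoprop-1-ene, CrCl2 (4 equiv), NiCl2 (1 mol%), DMSO, rt
Reagents that add atoms: (E)-1-iodoprop-1-ene C/C=C/I
Why: Nozaki–Hiyama–Kishi alkenylation adds only to the aldehyde, tolerating both lactone and ester Michael acceptors, with retention of the E geometry; the C2 mixture converges on oxidation.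

Step 30
Reactants: 35 allylic alcohols
Product: 36 (1S,5S,6R,7S,9R,10S)-C2 (E)-enone with C9-OTIPS
Conditions: MnO2, CH2Cl2, rt
Reagents that add atoms: none
Why: Allylic oxidation with MnO2 gives the E-crotonoyl ketone under neutral conditions without touching the tertiary alcohol.

Step 31
Reactants: 36 silyl ether
Product: 37 target CNP0149130.1
Conditions: HF·pyridine, THF, 0 °C → rt
Reagents that add atoms: none
Why: Fluoride desilylation releases C9–OH under mildly acidic conditions that preserve the angelate, enone and methylene lactone.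

**Compound list**
1 | methyl acrylate | C=CC(=O)OC | starting material
2 | methyl 2,3-dihydroxypropanoate (racemic) | OCC(O)C(=O)OC | intermediate
3 | methyl 3-(tert-butyldimethylsilyloxy)-2-hydroxypropanoate (racemic) | CC(C)(C)[Si](C)(C)OCC(O)C(=O)OC | intermediate
4 | methyl 3-(tert-butyldimethylsilyloxy)-2-oxopropanoate | CC(C)(C)[Si](C)(C)OCC(=O)C(=O)OC | intermediate
5 | S-ethyl propanethioate | CCC(=O)SCC | starting material
6 | (Z)-1-(ethylthio)-1-(trimethylsilyloxy)prop-1-ene | C/C=C(\SCC)O[Si](C)(C)C | intermediate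
7 | (1S,10R)-EtS-C9(=O)-C10H(Me)-C1(OTMS)(CO2Me)-C5H2-OTBS | CCSC(=O)[C@H](C)[C@@](O[Si](C)(C)C)(C(=O)OC)CO[Si](C)(C)C(C)(C)C | intermediate
8 | (1S,10R)-C9 aldehyde of 7 | O=C[C@H](C)[C@@](O[Si](C)(C)C)(C(=O)OC)CO[Si](C)(C)C(C)(C)C | intermediate
9 | (1S,10S)-C9 vinyl carbinol (C9 epimers), C1-OTMS | C=CC(O)[C@H](C)[C@@](O[Si](C)(C)C)(C(=O)OC)CO[Si](C)(C)C(C)(C)C | intermediate
10 | (1S,10R)-C9 vinyl ketone, C1-OTMS | C=CC(=O)[C@H](C)[C@@](O[Si](C)(C)C)(C(=O)OC)CO[Si](C)(C)C(C)(C)C | intermediate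
11 | (1S,10R)-C9 vinyl ketone, C1-OH | C=CC(=O)[C@H](C)[C@@](O)(C(=O)OC)CO[Si](C)(C)C(C)(C)C | intermediate
12 | (1S,9R,10S)-C1,C9-anti-diol | C=C[C@@H](O)[C@H](C)[C@@](O)(C(=O)OC)CO[Si](C)(C)C(C)(C)C | intermediate
13 | (1S,9R,10S)-C9-OTIPS ether of 12 | C=C[C@@H](O[Si](C(C)C)(C(C)C)C(C)C)[C@H](C)[C@@](O)(C(=O)OC)CO[Si](C)(C)C(C)(C)C | intermediate
14 | (1R,9R,10S)-C1-OH/C2H2-OH diol | C=C[C@@H](O[Si](C(C)C)(C(C)C)C(C)C)[C@H](C)[C@@](O)(CO)CO[Si](C)(C)C(C)(C)C | intermediate
15 | (1R,9R,10S)-C1/C2 acetonide, C5H2-OTBS | C=C[C@@H](O[Si](C(C)C)(C(C)C)C(C)C)[C@H](C)[C@]1(CO[Si](C)(C)C(C)(C)C)COC(C)(C)O1 | intermediate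
16 | (1S,9R,10S)-C1/C2 acetonide, C5H2-OH | C=C[C@@H](O[Si](C(C)C)(C(C)C)C(C)C)[C@H](C)[C@]1(CO)COC(C)(C)O1 | intermediate
17 | (1R,9R,10S)-C1/C2 acetonide, C5 aldehyde | C=C[C@@H](O[Si](C(C)C)(C(C)C)C(C)C)[C@H](C)[C@]1(C=O)COC(C)(C)O1 | intermediate
18 | allyl alcohol | C=CCO | starting material
19 | allyl methoxymethyl ether | C=CCOCOC | intermediate
20 | [(Z)-3-(methoxymethoxy)allyl]diisopinocampheylborane (from (+)-α-pinene) | COCO/C=C\CB([C@@H]1C[C@@H]2C[C@@H](C2(C)C)[C@H]1C)[C@@H]1C[C@@H]2C[C@@H](C2(C)C)[C@H]1C | intermediate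
21 | (1R,5S,6R,9R,10S)-diene, C5-OH, C6-OMOM | C=C[C@@H](O[Si](C(C)C)(C(C)C)C(C)C)[C@H](C)[C@]1([C@@H](O)[C@H](OCOC)C=C)COC(C)(C)O1 | intermediate
22 | (1R,5S,6R,9R,10S)-diene, C5-OTES, C6-OMOM | C=C[C@@H](O[Si](C(C)C)(C(C)C)C(C)C)[C@H](C)[C@]1([C@@H](O[Si](CC)(CC)CC)[C@H](OCOC)C=C)COC(C)(C)O1 | intermediate
23 | (1R,5S,6R,9R,10S)-cycloheptene, C6-OMOM | CC(C)[Si](C(C)C)(C(C)C)O[C@@H]2C=C[C@@H](OCOC)[C@H](O[Si](CC)(CC)CC)[C@]3(COC(C)(C)O3)[C@H]2C | intermediate
24 | (1R,5S,6R,9R,10S)-cycloheptene, C6-OH | CC(C)[Si](C(C)C)(C(C)C)O[C@@H]2C=C[C@@H](O)[C@H](O[Si](CC)(CC)CC)[C@]3(COC(C)(C)O3)[C@H]2C | intermediate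
25 | C6-O-(2-bromo-1-ethoxyethyl) acetal of 24 (acetal epimers) | CC(C)[Si](C(C)C)(C(C)C)O[C@@H]2C=C[C@@H](OC(CBr)OCC)[C@H](O[Si](CC)(CC)CC)[C@]3(COC(C)(C)O3)[C@H]2C | intermediate
26 | (1R,5S,6R,7S,9R,10S)-cis-fused 2-ethoxytetrahydrofuran | CC(C)[Si](C(C)C)(C(C)C)O[C@@H]2C[C@H]4CC(OCC)O[C@H]4[C@H](O[Si](CC)(CC)CC)[C@]3(COC(C)(C)O3)[C@H]2C | intermediate
27 | (1R,5S,6R,7S,9R,10S)-cis-fused γ-lactone | CC(C)[Si](C(C)C)(C(C)C)O[C@@H]2C[C@H]4CC(=O)O[C@H]4[C@H](O[Si](CC)(CC)CC)[C@]3(COC(C)(C)O3)[C@H]2C | intermediate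
28 | C11-(dimethylaminomethyl) lactone (C11 epimers) | CC(C)[Si](C(C)C)(C(C)C)O[C@@H]2C[C@H]4C(CN(C)C)C(=O)O[C@H]4[C@H](O[Si](CC)(CC)CC)[C@]3(COC(C)(C)O3)[C@H]2C | intermediate
29 | C11-(trimethylammoniomethyl) lactone iodide | CC(C)[Si](C(C)C)(C(C)C)O[C@@H]2C[C@H]4C(C[N+](C)(C)C)C(=O)O[C@H]4[C@H](O[Si](CC)(CC)CC)[C@]3(COC(C)(C)O3)[C@H]2C.[I-] | intermediate
30 | (1R,5S,6R,7S,9R,10S)-α-methylene lactone, C5-OTES | CC(C)[Si](C(C)C)(C(C)C)O[C@@H]2C[C@H]4C(=C)C(=O)O[C@H]4[C@H](O[Si](CC)(CC)CC)[C@]3(COC(C)(C)O3)[C@H]2C | intermediate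
31 | (1R,5S,6R,7S,9R,10S)-α-methylene lactone, C5-OH | CC(C)[Si](C(C)C)(C(C)C)O[C@@H]2C[C@H]4C(=C)C(=O)O[C@H]4[C@H](O)[C@]3(COC(C)(C)O3)[C@H]2C | intermediate
32 | (1R,5S,6R,7S,9R,10S)-C5 angelate, C1/C2 acetonide | CC(C)[Si](C(C)C)(C(C)C)O[C@@H]2C[C@H]4C(=C)C(=O)O[C@H]4[C@H](OC(=O)/C(C)=C\C)[C@]3(COC(C)(C)O3)[C@H]2C | intermediate
33 | (1R,5S,6R,7S,9R,10S)-C1-OH/C2H2-OH diol | CC(C)[Si](C(C)C)(C(C)C)O[C@@H]2C[C@H]4C(=C)C(=O)O[C@H]4[C@H](OC(=O)/C(C)=C\C)[C@](O)(CO)[C@H]2C | intermediate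
34 | (1S,5S,6R,7S,9R,10S)-C2 aldehyde | CC(C)[Si](C(C)C)(C(C)C)O[C@@H]2C[C@H]4C(=C)C(=O)O[C@H]4[C@H](OC(=O)/C(C)=C\C)[C@](O)(C=O)[C@H]2C | intermediate
35 | (1R,5S,6R,7S,9R,10S)-C2 (E)-propenyl carbinol (C2 epimers) | CC(C)[Si](C(C)C)(C(C)C)O[C@@H]2C[C@H]4C(=C)C(=O)O[C@H]4[C@H](OC(=O)/C(C)=C\C)[C@](O)(C(O)/C=C/C)[C@H]2C | intermediate
36 | (1S,5S,6R,7S,9R,10S)-C9-OTIPS ether of the target | CC(C)[Si](C(C)C)(C(C)C)O[C@@H]2C[C@H]4C(=C)C(=O)O[C@H]4[C@H](OC(=O)/C(C)=C\C)[C@](O)(C(=O)/C=C/C)[C@H]2C | intermediate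
37 | CNP0149130.1 (1S,5S,6R,7S,9R,10S) | C=C1C(=O)O[C@@H]2[C@H]1C[C@@H](O)[C@H](C)[C@@](O)(C(=O)/C=C/C)[C@H]2OC(=O)/C(C)=C\C | target

**Totals**
Total step count: 31. Longest linear sequence: 29 steps (steps 1–3, 5–14 and 16–31, from methyl acrylate); steps 4 and 15 are one-step side branches.

**Steps most likely to fail, with fallbacks**

Step 5 (enantioselective aldol on a keto ester not covered by precedent; ee or syn selectivity may drop). Fallback, from catalyst to auxiliary control: set out from 4 and add to it the titanium enolate (TiCl4, i-Pr2NEt, CH2Cl2, −78 °C) of commercial 4-benzyl-3-propanoyl-1,3-oxazolidin-2-one (the enantiomer that delivers the 10R configuration) to give the imide aldol adduct F1, in which the auxiliary fixes C10 and any C1 epimer is removed by chromatography. Exchange the auxiliary with LiSEt (EtSH, n-BuLi, THF, 0 °C) to give the hydroxy thioester F2, then silylate with TMSOTf/2,6-lutidine to come back to the route at 7.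

Step 19 (MOM removal beside a ketal and two silyl ethers may not be selective). Fallback, an oxidatively cleaved C6 group instead: set out from 17 and use the (Z)-γ-(4-methoxyphenoxy)allyl borane F3 (from allyl 4-methoxyphenyl ether, sec-BuLi, (−)-Ipc2BOMe, BF3·OEt2) in place of 20 to give the C6 aryl ether F4. Silylate with TESOTf to the TES ether F5, close the ring with second-generation Grubbs catalyst to the cycloheptene F6, and cleave the aryl ether with (NH4)2Ce(NO3)6 (MeCN/H2O, pyridine buffer, 0 °C) to come back at 24.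

Step 26 (very hindered C5–OH; angelate may isomerise to tiglate under forcing acylation). Fallback, build the Z-alkene after acylation: set out from 31 and acylate with 2-[bis(2,2,2-trifluoroethoxy)phosphoryl]propanoic acid (DCC, DMAP, CH2Cl2) to the phosphonate ester F7. A Still–Gennari olefination with acetaldehyde (KN(SiMe3)2, 18-crown-6, THF, −78 °C) then gives the (Z)-2-methylbut-2-enoate and comes back at 32.

**Further compounds**
F1 | step 5 | 4-benzyl-oxazolidinone imide aldol adduct (1S,10R), C1-OH (the auxiliary, a single enantiomer, is drawn without its configuration) | O=C1OCC(Cc2ccccc2)N1C(=O)[C@H](C)[C@@](O)(C(=O)OC)CO[Si](C)(C)C(C)(C)C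
F2 | step 5 | (1S,10R)-hydroxy thioester (7 without TMS) | CCSC(=O)[C@H](C)[C@@](O)(C(=O)OC)CO[Si](C)(C)C(C)(C)C
F3 | step 19 | [(Z)-3-(4-methoxyphenoxy)allyl]diisopinocampheylborane | COc1ccc(O/C=C\CB([C@@H]2C[C@@H]3C[C@@H](C3(C)C)[C@H]2C)[C@@H]2C[C@@H]3C[C@@H](C3(C)C)[C@H]2C)cc1
F4 | step 19 | (1R,5S,6R,9R,10S)-diene, C5-OH, C6-O-(4-methoxyphenyl) | C=C[C@@H](O[Si](C(C)C)(C(C)C)C(C)C)[C@H](C)[C@]1([C@@H](O)[C@H](Oc2ccc(OC)cc2)C=C)COC(C)(C)O1
F5 | step 19 | C5-OTES ether of F4 | C=C[C@@H](O[Si](C(C)C)(C(C)C)C(C)C)[C@H](C)[C@]1([C@@H](O[Si](CC)(CC)CC)[C@H](Oc2ccc(OC)cc2)C=C)COC(C)(C)O1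
F6 | step 19 | cycloheptene with C6-O-(4-methoxyphenyl) | CC(C)[Si](C(C)C)(C(C)C)O[C@@H]2C=C[C@@H](Oc4ccc(OC)cc4)[C@H](O[Si](CC)(CC)CC)[C@]3(COC(C)(C)O3)[C@H]2C
F7 | step 26 | C5-O-[2-(bis(2,2,2-trifluoroethoxy)phosphoryl)propanoyl] ester of 31 | CC(C)[Si](C(C)C)(C(C)C)O[C@@H]2C[C@H]4C(=C)C(=O)O[C@H]4[C@H](OC(=O)C(C)P(=O)(OCC(F)(F)F)OCC(F)(F)F)[C@]3(COC(C)(C)O3)[C@H]2C
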